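The cyclohexene ring C1–C6 is traced back to a 7-oxabicyclo[2.2.1]heptene. The tertiary carbinol carbon C1 (bearing C7) and the alkene carbon C4 lie 1,4 across the ring, where a furan oxygen can span it. One enantioselective Diels–Alder reaction joins furfuryl benzoate, which already carries the C7 ester, to 2-bromoacrolein. It forms C1–C6 and C4–C5, closes the carbocycle and fixes C1 absolutely. The C(Br)CHO carbon is a masked C6 ketone. Once unmasked, it is enolised toward C5 and the C4–O bond is broken by β-elimination, freeing the C1 oxygen and creating C4=C5. An exo epoxide supplies O2 and, through inversion, O3. The ketone is reduced last.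

Key step: step 3

Numbering: target numbering is used throughout. C1 is the carbinol carbon bearing C7H2OBz, C2 and C3 are the acetoxy carbons, C4=C5 is the alkene, and C6 is the secondary carbinol carbon. The bicyclic names use their own locants.
Structure check: the target is (1S,2R,3S,6S). O1, O2 and O6 lie on one ring face; O3 and C7 lie on the other.
Assumption: the (S)-tryptophan-derived catalyst is taken to induce the same sense with the substituted furan as with unsubstituted dienes (2R bromo aldehydes). If the opposite sense were found, the (R)-catalyst would be used.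

Step 1
Reactants: 1 furfuryl alcohol; 2 benzoyl chloride
Product: 3 furfuryl benzoate
Conditions: Et3N, DMAP (cat.), CH2Cl2, 0 °C → rt
Reagents that add atoms: none
Why: DMAP-catalysed O-acylation of a primary alcohol is reliable, the basic medium protects the acid-sensitive furfuryl system, and no stereocentre is involved.

Step 2
Reactants: 4 acrolein
Product: 6 2-bromoacrolein, via 2,3-dibromopropanal 5 (not isolated)
Conditions: Br2, CH2Cl2, −78 °C; then Et3N, −78 → 0 °C; distil
Reagents that add atoms: bromine, BrBr
Why: Bromine addition to the alkene followed by amine-induced loss of HBr from the acidic α-position (bromination–dehydrobromination) is the standard preparation of this dienophile, which is used fresh.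

Step 3
Reactants: 3 furfuryl benzoate; 6 2-bromoacrolein
Product: 7 (1S,2R,4R)-1-(benzoyloxymethyl)-2-endo-bromo-7-oxabicyclo[2.2.1]hept-5-ene-2-exo-carbaldehyde
Conditions: (S)-2-butyl-4-(1H-indol-3-ylmethyl)-3-(4-methylbenzenesulfonyl)-1,3,2-oxazaborolidin-5-one (20 mol %, made beforehand from N-tosyl-(S)-tryptophan and BuB(OH)2), CH2Cl2, −78 °C; quench at −78 °C with aq. NaHCO3
Reagents that add atoms: none
Why: Boron binds the formyl oxygen of s-cis 6 and lowers its LUMO, so the furan adds in a concerted but asynchronous normal-demand [4+2] cycloaddition in which the unsubstituted furan α-carbon (C4) bonds to the CH2 terminus (C5) ahead of C1–C6. The closest known reaction type is the oxazaborolidinone-catalysed enantioselective Diels–Alder reaction of furan itself with 2-haloacroleins. The carbocycle C1–C6 closes by cycloaddition, both σ-bonds being made suprafacially on each partner, and the furan oxygen ends up as the one-atom bridge between C1 and C4. C6 is set by two elements: 2-haloacroleins prefer the transition state with CHO exo and Br endo, and the catalyst indole ring stacks over one face of the bound enal and leaves only the other open; C1 and C4 follow from this face choice because the diene adds suprafacially in one orientation. The step needs ortho regioselectivity, secured by the match between the larger HOMO coefficient at the free α-carbon of 3 and the β-carbon of the enal. It also needs cycloaddition to win over conjugate alkylation of the furan and over cycloreversion, secured by −78 °C, the mild neutral Lewis acid, the cold basic quench and the electron-poor ester that disfavours ionisation at C7.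

Step 4
Reactants: 7 bromo aldehyde
Product: 8 (1S,2R,4R)-1-(benzoyloxymethyl)-2-endo-bromo-7-oxabicyclo[2.2.1]hept-5-ene-2-exo-carboxylic acid
Conditions: NaClO2, NaH2PO4, 2-methyl-2-butene, t-BuOH/H2O, 0 °C; used at once
Reagents that add atoms: sodium chlorite, [Na+].[O-]Cl=O
Why: The Pinnick oxidation converts the non-enolisable aldehyde into the acid under buffered conditions at 0 °C that spare benzoate, tertiary bromide and strained alkene (the scavenger traps HOCl) and leave little time for cycloreversion, with no stereocentre changed.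

Step 5
Reactants: 8 bromo acid
Product: 9 (1R,2R,4R,5R,6R)-1-(benzoyloxymethyl)-2-endo-bromo-5,6-exo-epoxy-7-oxabicyclo[2.2.1]heptane-2-exo-carboxylic acid
Conditions: dimethyldioxirane, acetone, 0 °C → rt
Reagents that add atoms: dimethyldioxirane, CC1(C)OO1
Why: Concerted dioxirane epoxidation reaches the 7-oxanorbornene alkene only from the exo face, because the C5–C6 bridge and its endo bromine screen the endo face; this sets C2 and C3 with the oxirane oxygen cis to O1, blocks retro-Diels–Alder cleavage, and precedes ketone unmasking so that no Baeyer–Villiger pathway exists.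

Step 6
Reactants: 9 epoxy bromo acid
Product: 12 (1R,4R,5R,6R)-1-(benzoyloxymethyl)-5,6-exo-epoxy-7-oxabicyclo[2.2.1]heptan-2-one, via acyl azide 10 (not isolated), via bromo isocyanate 11 (not isolated)
Conditions: (PhO)2P(O)N3, Et3N (1.0 equiv each), toluene, rt then 80 °C; then AcOH/H2O/THF, 40 °C
Reagents that add atoms: diphenylphosphoryl azide, [N-]=[N+]=NP(=O)(Oc1ccccc1)Oc1ccccc1 (nitrogen of 10 and 11); water, O (ketone oxygen of 12)
Why: The Curtius rearrangement of the α-bromo acyl azide gives the α-bromo isocyanate with retention, and its hydrolysis yields a geminal bromo amine that collapses through the imine to the ketone (the classical unmasking of α-haloacrylic ketene equivalents); the medium is never strongly basic, so the benzoate survives, and the released ammonia takes up the HBr, so the rigid exo oxirane is not attacked.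

Step 7
Reactants: 12 epoxy ketone
Product: 14 [(1R,2R,3R)-1-(tert-butyldimethylsilyloxy)-2,3-epoxy-6-oxocyclohex-4-en-1-yl]methyl benzoate, via silyl enol ether 13 (not isolated)
Conditions: TBSOTf, Et3N, CH2Cl2, 0 °C → rt
Reagents that add atoms: tert-butyldimethylsilyl triflate, CC(C)(C)[Si](C)(C)OS(=O)(=O)C(F)(F)F
Why: Soft enolisation can only go toward C5 because C1 is quaternary, and silyl triflate activation of the bridge oxygen then triggers β-elimination of the C4–O bond, a known opening of 7-oxanorbornan-2-ones including their 5,6-exo-epoxides; O1 is capped as its silyl ether as it is released, so no alkoxide can attack the benzoate, and C1, C2 and C3 are untouched.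

Step 8
Reactants: 14 epoxy enone
Product: 16 [(1R,2R,3S)-2,3-diacetoxy-1-(tert-butyldimethylsilyloxy)-6-oxocyclohex-4-en-1-yl]methyl benzoate, via hydroxy acetate 15 (not isolated)
Conditions: KOAc, AcOH, 50 °C; evaporate; then Ac2O, pyridine, DMAP (cat.), CH2Cl2, 0 °C → rt
Reagents that add atoms: acetic acid, CC(=O)O; acetic anhydride, CC(=O)OC(C)=O
Why: Acetate opens the oxirane by SN2 attack with inversion at C3, the allylic and less hindered terminus (C2 is neopentyl-like next to quaternary C1, and the electron-poor enone excludes SN1 and SN2′ courses), which gives the 2,3-trans arrangement; DMAP-catalysed acetylation of the crude material then funnels the hydroxy acetate, any acetyl-migrated isomer and any diol into one diacetate while O1 stays silylated.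

Step 9
Reactants: 16 diacetoxy enone
Product: 17 [(1S,2R,3S,6S)-2,3-diacetoxy-1-(tert-butyldimethylsilyloxy)-6-hydroxycyclohex-4-en-1-yl]methyl benzoate
Conditions: NaBH4, CeCl3·7H2O, MeOH, −78 °C
Reagents that add atoms: none
Why: The Luche reduction gives 1,2-addition, and in the favoured half-chair (C2-OAc, C3-OAc and C7 equatorial, C1-OTBS axial) the small hydride enters axially, anti to the axial C1–O bond as the polar Felkin–Anh model also requires, so the new C6 hydroxyl comes out cis to O1, with esters and silyl ether inert at this temperature.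

Step 10
Reactants: 17 silyl ether
Product: 18 [(1S,2R,3S,6S)-2,3-diacetoxy-1,6-dihydroxycyclohex-4-en-1-yl]methyl benzoate (target)
Conditions: 48% aq. HF, MeCN, 0 °C → rt
Reagents that add atoms: none
Why: Fluoride-driven desilylation in an acidic medium removes the tertiary silyl ether without forming alkoxides that would let acetyl or benzoyl groups migrate, and no stereocentre is touched.

Compound list
1 | furfuryl alcohol | OCc1ccco1 | starting material
2 | benzoyl chloride | O=C(Cl)c1ccccc1 | starting material
3 | furfuryl benzoate | O=C(OCc1ccco1)c1ccccc1 | intermediate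
4 | acrolein | C=CC=O | starting material
5 | 2,3-dibromopropanal (racemic, not isolated) | O=CC(Br)CBr | intermediate
6 | 2-bromoacrolein | C=C(Br)C=O | intermediate
7 | (1S,2R,4R)-1-(benzoyloxymethyl)-2-endo-bromo-7-oxabicyclo[2.2.1]hept-5-ene-2-exo-carbaldehyde | O=C[C@@]1(Br)C[C@@H]2C=C[C@@]1(COC(=O)c3ccccc3)O2 | intermediate
8 | (1S,2R,4R)-1-(benzoyloxymethyl)-2-endo-bromo-7-oxabicyclo[2.2.1]hept-5-ene-2-exo-carboxylic acid | OC(=O)[C@@]1(Br)C[C@@H]2C=C[C@@]1(COC(=O)c3ccccc3)O2 | intermediate
9 | (1R,2R,4R,5R,6R)-1-(benzoyloxymethyl)-2-endo-bromo-5,6-exo-epoxy-7-oxabicyclo[2.2.1]heptane-2-exo-carboxylic acid | OC(=O)[C@@]1(Br)C[C@@H]2[C@H]3O[C@H]3[C@@]1(COC(=O)c4ccccc4)O2 | intermediate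
10 | acyl azide of 9 (2-exo-carbonyl azide, not isolated) | [N-]=[N+]=NC(=O)[C@@]1(Br)C[C@@H]2[C@H]3O[C@H]3[C@@]1(COC(=O)c4ccccc4)O2 | intermediate
11 | 2-endo-bromo-2-exo-isocyanato analogue of 9 (not isolated) | O=C=N[C@@]1(Br)C[C@@H]2[C@H]3O[C@H]3[C@@]1(COC(=O)c4ccccc4)O2 | intermediate
12 | (1R,4R,5R,6R)-1-(benzoyloxymethyl)-5,6-exo-epoxy-7-oxabicyclo[2.2.1]heptan-2-one | O=C1C[C@@H]2[C@H]3O[C@H]3[C@@]1(COC(=O)c4ccccc4)O2 | intermediate
13 | (1R,4R,5R,6R)-1-(benzoyloxymethyl)-2-(tert-butyldimethylsilyloxy)-5,6-exo-epoxy-7-oxabicyclo[2.2.1]hept-2-ene (not isolated) | CC(C)(C)[Si](C)(C)OC1=C[C@@H]2[C@H]3O[C@H]3[C@@]1(COC(=O)c4ccccc4)O2 | intermediate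
14 | [(1R,2R,3R)-1-(tert-butyldimethylsilyloxy)-2,3-epoxy-6-oxocyclohex-4-en-1-yl]methyl benzoate (oxirane oxygen cis to O1) | O=C1C=C[C@H]2O[C@H]2[C@@]1(COC(=O)c3ccccc3)O[Si](C)(C)C(C)(C)C | intermediate
15 | [(1R,2R,3S)-3-acetoxy-1-(tert-butyldimethylsilyloxy)-2-hydroxy-6-oxocyclohex-4-en-1-yl]methyl benzoate (not isolated) | O=C1C=C[C@H](OC(C)=O)[C@@H](O)[C@@]1(COC(=O)c2ccccc2)O[Si](C)(C)C(C)(C)C | intermediate
16 | [(1R,2R,3S)-2,3-diacetoxy-1-(tert-butyldimethylsilyloxy)-6-oxocyclohex-4-en-1-yl]methyl benzoate | O=C1C=C[C@H](OC(C)=O)[C@@H](OC(C)=O)[C@@]1(COC(=O)c2ccccc2)O[Si](C)(C)C(C)(C)C | intermediate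
17 | [(1S,2R,3S,6S)-2,3-diacetoxy-1-(tert-butyldimethylsilyloxy)-6-hydroxycyclohex-4-en-1-yl]methyl benzoate | O[C@H]1C=C[C@H](OC(C)=O)[C@@H](OC(C)=O)[C@@]1(COC(=O)c2ccccc2)O[Si](C)(C)C(C)(C)C | intermediate
18 | [(1S,2R,3S,6S)-2,3-diacetoxy-1,6-dihydroxycyclohex-4-en-1-yl]methyl benzoate | CC(=O)O[C@H]1C=C[C@H](O)[C@@](O)(COC(=O)c2ccccc2)[C@@H]1OC(C)=O | target

Total step count: 10. Longest linear sequence: 9 (steps 1 and 3–10; step 2 is a one-step side branch).

Steps most likely to fail

Step 3, cycloaddition. Several processes could interfere: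
- Conjugate alkylation at the free furan α-position could overtake ring closure, because C1–C6 joins two fully substituted carbons.
- The adduct could revert on warming.
- The ester carbonyl could compete for boron.
- Enantioface discrimination could be insufficient.

Fallback, from 3 and 6 back to 9: asymmetric catalysis is replaced by classical resolution. Compounds 3 and 6 are combined without Lewis acid (concentrated CH2Cl2, 0–25 °C, or about 10 kbar) to give the racemic adduct F1. This is oxidised at once as in step 4 to the racemic bromo acid F2, then epoxidised as in step 5 to the racemic epoxy acid F3, which can no longer revert. Crystallisation with 1-phenylethylamine (the enantiomer that precipitates 9) gives the salt of the wanted enantiomer F4, and acidification returns 9.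

Step 8, oxirane opening on the enone. Three processes could interfere:
- The electron-poor oxirane could open slowly.
- The C7 benzoate carbonyl could participate at C2.
- Elimination toward a cyclohexadienone could occur on heating.

Fallback, from 14 to 18: the oxidation level is changed before the opening.
- Luche reduction of 14, with hydride arriving anti to OTBS and away from the oxirane oxygen, gives the epoxy allylic alcohol F5.
- TBSOTf/2,6-lutidine gives the bis-silyl ether F6.
- The oxirane is now an ordinary, more reactive vinyl oxirane and is opened at allylic C3 with KOAc/AcOH near room temperature to the hydroxy acetate F7.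
- Ac2O/pyridine gives the bis-silyl diacetate F8.
- Aqueous HF in MeCN removes both silyl groups and delivers 18.

Step 6, unmasking of the ketone. Three processes could interfere:
- Azide transfer to a carboxyl flanked by two fully substituted carbons could be slow.
- HBr could be lost on heating.
- Bromide could attack the oxirane during hydrolysis.

Fallback, from 7 to 12: the extra carbon is removed by glycol cleavage, with no heating.
- NaBH4 reduces 7 to the bromohydrin F9.
- NaH in THF closes the spiro-oxirane F10, the exo alkoxide displacing the endo bromide from the rear.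
- H5IO6 in aqueous THF hydrolyses F10 at its CH2 terminus to the diol F11 and cleaves this in the same flask to the bicyclic alkenone F12.
- Dimethyldioxirane, which does not cause Baeyer–Villiger oxidation, epoxidises the exo face to give 12.

Further compounds
F1 | step 3 | racemic 7 (1:1 mixture of 7 and its mirror image; mirror image drawn) | O=C[C@]1(Br)C[C@H]2C=C[C@]1(COC(=O)c3ccccc3)O2
F2 | step 3 | racemic 8 (mirror image drawn) | OC(=O)[C@]1(Br)C[C@H]2C=C[C@]1(COC(=O)c3ccccc3)O2
F3 | step 3 | racemic 9 (mirror image drawn) | OC(=O)[C@]1(Br)C[C@H]2[C@@H]3O[C@@H]3[C@]1(COC(=O)c4ccccc4)O2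
F4 | step 3 | 1-phenylethylammonium salt of 9 (hand of the amine not drawn) | CC([NH3+])c1ccccc1.[O-]C(=O)[C@@]1(Br)C[C@@H]2[C@H]3O[C@H]3[C@@]1(COC(=O)c4ccccc4)O2
F5 | step 8 | [1-(tert-butyldimethylsilyloxy)-2,3-epoxy-6-hydroxycyclohex-4-en-1-yl]methyl benzoate with O1, oxirane oxygen and O6 all cis | O[C@H]1C=C[C@H]2O[C@H]2[C@@]1(COC(=O)c3ccccc3)O[Si](C)(C)C(C)(C)C
F6 | step 8 | 6-O-tert-butyldimethylsilyl ether of F5 | CC(C)(C)[Si](C)(C)O[C@H]1C=C[C@H]2O[C@H]2[C@@]1(COC(=O)c3ccccc3)O[Si](C)(C)C(C)(C)C
F7 | step 8 | 1,6-bis-O-TBS 3-acetoxy-2-hydroxy compound (C3 inverted) | CC(C)(C)[Si](C)(C)O[C@H]1C=C[C@H](OC(C)=O)[C@@H](O)[C@@]1(COC(=O)c2ccccc2)O[Si](C)(C)C(C)(C)C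
F8 | step 8 | 1,6-bis-O-TBS ether of 18 | CC(C)(C)[Si](C)(C)O[C@H]1C=C[C@H](OC(C)=O)[C@@H](OC(C)=O)[C@@]1(COC(=O)c2ccccc2)O[Si](C)(C)C(C)(C)C
F9 | step 6 | [2-endo-bromo-2-exo-(hydroxymethyl)-7-oxabicyclo[2.2.1]hept-5-en-1-yl]methyl benzoate | OC[C@@]1(Br)C[C@@H]2C=C[C@@]1(COC(=O)c3ccccc3)O2
F10 | step 6 | spiro-oxirane at bicyclic C2 (oxygen exo, CH2 endo) | C1O[C@]12C[C@@H]3C=C[C@@]2(COC(=O)c4ccccc4)O3
F11 | step 6 | 2-exo-hydroxy-2-endo-(hydroxymethyl) diol | OC[C@]1(O)C[C@@H]2C=C[C@@]1(COC(=O)c3ccccc3)O2
F12 | step 6 | (1S,4R)-1-(benzoyloxymethyl)-7-oxabicyclo[2.2.1]hept-5-en-2-one | O=C1C[C@@H]2C=C[C@@]1(COC(=O)c3ccccc3)O2
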